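The synthesis rests on cutting the C3–C1' bond (isoflavone numbering) of furan ring D, the single carbon–carbon link between the chromone (rings A and C) and ring B. Its partner in ring D, the C2–O–C2' ether, is installed earlier by displacing a 2-sulfonylchromone with a phenol. The precursor is therefore a bis-MOM 2-aryloxychromone that already carries the dihydropyran on ring A and the chromene on ring B. One palladium-catalysed double C–H coupling joins chromone C3–H to C1'–H and closes ring D. It exploits the fact that C3', the other carbon ortho to the ether oxygen, is blocked by the chromene carbon. Acid then frees both phenols.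

Key step: step 11

Remark on the chemistry: isoflavone numbering is used for the core (chromone O1–C8a, ring B C1'–C6'). The target holds no stereocentre, so no step has to control configuration.

Design points:
- **Order on ring B.** In 3,4-dihydroxybenzaldehyde the more acidic 4-OH takes the MOM group first. The propargyl ether then sits on O3, and the Claisen terminus is the carbon between O3 and the future O2'.
- **Timing of the oxidations.** Both peracid oxidations are run before any chromene double bond exists.
- **Timing of chromene closure.** The chromene is closed only after the phenol oxygen is bonded to the chromone. A free hydroxyl beside the allenyl group would offer a second oxygen for pyran closure and lead to an isomeric chromene.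
- **Protection on ring A.** The MOM group must sit on the chroman 7-OH, so that the pyranone closes through the 5-OH and gives the angular [2,3-h] fusion.

Step 1
Reactants: 1 2,4,6-trihydroxyacetophenone; 2 2-methylbut-3-en-2-ol
Product: 4 1-(5,7-dihydroxy-2,2-dimethylchroman-6-yl)ethanone, via 3-prenylphloroacetophenone 3 (not isolated)
Conditions: 1 (1.5 equiv), BF3·OEt2 (0.5 equiv), 1,4-dioxane, 25 → 60 °C
Reagents that add atoms: none
Why: Friedel–Crafts alkylation by the dimethylallyl cation at one of the two equivalent free ring carbons gives 3, and the same acid then adds the unchelated para hydroxyl across the prenyl double bond in the Markovnikov sense, so the 6-acetylchroman should prevail over the 8-acetyl isomer (removed by chromatography), while the excess of 1 curbs double alkylation.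

Step 2
Reactants: 4 1-(5,7-dihydroxy-2,2-dimethylchroman-6-yl)ethanone
Product: 5 1-[5-hydroxy-7-(methoxymethoxy)-2,2-dimethylchroman-6-yl]ethanone
Conditions: MOMCl (1.05 equiv), iPr2NEt (1.2 equiv), CH2Cl2, 0 °C
Reagents that add atoms: chloromethyl methyl ether (MOMCl), COCCl
Why: In this phenol O-alkylation the 7-OH has only H-8 beside it whereas the 5-OH is wedged between the acetyl group and the C4 methylene, so the first MOM group should enter at O7, and the remaining 5-OH is then held in a chelate with the ketone that stops a second alkylation.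

Step 3
Reactants: 5 1-[5-hydroxy-7-(methoxymethoxy)-2,2-dimethylchroman-6-yl]ethanone
Product: 6 4-hydroxy-5-(methoxymethoxy)-8,8-dimethyl-9,10-dihydro-2H,8H-pyrano[2,3-h]chromene-2-thione
Conditions: CS2 (3 equiv), KOtBu (3.5 equiv), THF, 0 °C → rt; AcOH quench to pH 5
Reagents that add atoms: carbon disulfide, S=C=S
Why: Claisen-type thioacylation of the methyl ketone enolate gives a β-oxodithioate whose thiocarbonyl is attacked by the neighbouring phenoxide with loss of hydrosulfide, the standard entry to 4-hydroxychromene-2-thiones (also with a substituent at C8), and the MOM acetal is inert to base.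

Step 4
Reactants: 6 4-hydroxy-5-(methoxymethoxy)-8,8-dimethyl-9,10-dihydro-2H,8H-pyrano[2,3-h]chromene-2-thione
Product: 7 5-(methoxymethoxy)-8,8-dimethyl-2-(methylsulfanyl)-9,10-dihydro-4H,8H-pyrano[2,3-h]chromen-4-one
Conditions: MeI (1.1 equiv), K2CO3 (1.2 equiv), acetone, rt
Reagents that add atoms: iodomethane, CI
Why: The ambident anion of 6 is alkylated by the soft electrophile at sulfur (S-alkylation), which fixes the 4-chromone tautomer.

Step 5
Reactants: 7 5-(methoxymethoxy)-8,8-dimethyl-2-(methylsulfanyl)-9,10-dihydro-4H,8H-pyrano[2,3-h]chromen-4-one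
Product: 8 5-(methoxymethoxy)-8,8-dimethyl-2-(methylsulfonyl)-9,10-dihydro-4H,8H-pyrano[2,3-h]chromen-4-one
Conditions: mCPBA (2.3 equiv), CH2Cl2, 0 °C → rt
Reagents that add atoms: 3-chloroperbenzoic acid (mCPBA), O=C(OO)c1cccc(Cl)c1
Why: Peracid oxidation of a sulfide to the sulfone is reliable here because 7 holds no isolated alkene and its enone double bond is electron-poor.

Step 6
Reactants: 9 3,4-dihydroxybenzaldehyde
Product: 10 3-hydroxy-4-(methoxymethoxy)benzaldehyde
Conditions: MOMCl (1.0 equiv), K2CO3 (1.1 equiv), acetone, 0 °C → rt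
Reagents that add atoms: chloromethyl methyl ether (MOMCl), COCCl
Why: In this selective phenol O-alkylation the 4-OH is para to the formyl group and clearly the more acidic, so one equivalent of mild base forms only its phenoxide and leaves O3 free for the propargyl group.

Step 7
Reactants: 10 3-hydroxy-4-(methoxymethoxy)benzaldehyde; 11 3-chloro-3-methylbut-1-yne
Product: 12 4-(methoxymethoxy)-3-[(2-methylbut-3-yn-2-yl)oxy]benzaldehyde
Conditions: DBU (1.3 equiv), CuCl2·2H2O (1 mol %), MeCN, 0 °C
Reagents that add atoms: none
Why: Copper-catalysed propargylic substitution of a tertiary propargyl chloride by a phenoxide is the standard route to aryl 1,1-dimethylpropargyl ethers and outruns elimination at low temperature.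

Step 8
Reactants: 12 4-(methoxymethoxy)-3-[(2-methylbut-3-yn-2-yl)oxy]benzaldehyde
Product: 14 4-(methoxymethoxy)-3-[(2-methylbut-3-yn-2-yl)oxy]phenol, via aryl formate 13 (not isolated)
Conditions: mCPBA (1.3 equiv), CH2Cl2, 0 °C → rt; aq. NaHCO3 wash; then K2CO3 (10 mol %), MeOH, 0 °C
Reagents that add atoms: 3-chloroperbenzoic acid (mCPBA), O=C(OO)c1cccc(Cl)c1
Why: In the Baeyer–Villiger oxidation the aryl group, activated by the para OMOM substituent, migrates in preference to hydride, the alkyne is inert to peracid (a chromene would not be), and catalytic methanolysis of the formate releases the phenol.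

Step 9
Reactants: 8 5-(methoxymethoxy)-8,8-dimethyl-2-(methylsulfonyl)-9,10-dihydro-4H,8H-pyrano[2,3-h]chromen-4-one; 14 4-(methoxymethoxy)-3-[(2-methylbut-3-yn-2-yl)oxy]phenol
Product: 15 5-(methoxymethoxy)-2-{4-(methoxymethoxy)-3-[(2-methylbut-3-yn-2-yl)oxy]phenoxy}-8,8-dimethyl-9,10-dihydro-4H,8H-pyrano[2,3-h]chromen-4-one
Conditions: K2CO3 (1.5 equiv), DMF, rt, N2
Reagents that add atoms: none
Why: Addition–elimination at the vinylogous acyl carbon C2 is known for 2-sulfonylchromones with amines and phenoxides, and methanesulfinate leaves far more readily than the ring A phenoxide, so the pyranone should stay closed.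

Step 10
Reactants: 15 5-(methoxymethoxy)-2-{4-(methoxymethoxy)-3-[(2-methylbut-3-yn-2-yl)oxy]phenoxy}-8,8-dimethyl-9,10-dihydro-4H,8H-pyrano[2,3-h]chromen-4-one
Product: 17 5-(methoxymethoxy)-2-{[8-(methoxymethoxy)-2,2-dimethyl-2H-chromen-5-yl]oxy}-8,8-dimethyl-9,10-dihydro-4H,8H-pyrano[2,3-h]chromen-4-one, via ortho-allenylphenol 16 (not isolated)
Conditions: o-xylene, 145 °C, N2
Reagents that add atoms: none
Why: The aromatic propargyl Claisen rearrangement, tautomerisation to 16, 1,5-hydrogen shift and oxa-6π electrocyclisation can use only C3' (the other ortho carbon bears OMOM), and only O4' can close the pyran because O2' is already bound to the chromone, so a single chromene should form under neutral conditions that spare both MOM groups.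

Step 11
Reactants: 17 5-(methoxymethoxy)-2-{[8-(methoxymethoxy)-2,2-dimethyl-2H-chromen-5-yl]oxy}-8,8-dimethyl-9,10-dihydro-4H,8H-pyrano[2,3-h]chromen-4-one
Product: 18 formosanatin D bis(methoxymethyl) ether
Conditions: Pd(OAc)2 (10 mol %), AgOAc (2.5 equiv), CsO2CCMe3 (50 mol %), 1,4-dioxane, 100 °C, N2
Reagents that add atoms: none
Why: Electrophilic divalent palladium should metalate chromone C3, the α-carbon of an enone whose β-carbon C2 bears two oxygens and therefore the most nucleophilic site, and a pivalate ligand then removes the nearby ring B proton by concerted metalation–deprotonation to give a six-membered palladacycle (Pd, C3, C2, O, C2', C1'). Reductive elimination forms C3–C1' and so closes the five-membered furan ring D at its carbon–carbon edge, after which AgOAc returns zerovalent palladium to the divalent state. The closest known reaction type is the intramolecular dehydrogenative double C–H coupling that converts 4-aryloxycoumarins into coumestans and diaryl ethers into dibenzofurans. No stereocentre is formed. The step needs site selectivity on ring B, which is structural because C3' carries the chromene carbon and only C1'–H lies ortho to the ether oxygen, and it needs chemoselectivity against the chromene double bond, where insertion of the C3–palladium bond would leave an alkylpalladium with no syn β-hydrogen (the neighbouring CMe2 carbon is quaternary) and hence no productive exit. The carboxylate buffer keeps the medium only weakly acidic, which should protect both MOM acetals and the chromene.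

Step 12
Reactants: 18 formosanatin D bis(methoxymethyl) ether
Product: 19 formosanatin D
Conditions: dilute aq. HCl, MeOH–THF, 45 °C
Reagents that add atoms: none
Why: Acid-catalysed acetal exchange with methanol removes both MOM groups under conditions that 2,2-dimethylchromenes and the aromatic furochromone core normally tolerate, and the freed 5-OH is stabilised by chelation to C4=O.

Compound list
1 | 2,4,6-trihydroxyacetophenone | CC(=O)c1c(O)cc(O)cc1O | starting material
2 | 2-methylbut-3-en-2-ol | CC(C)(O)C=C | starting material
3 | 1-[2,4,6-trihydroxy-3-(3-methylbut-2-en-1-yl)phenyl]ethanone (3-prenylphloroacetophenone) | CC(=O)c1c(O)cc(O)c(CC=C(C)C)c1O | intermediate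
4 | 1-(5,7-dihydroxy-2,2-dimethylchroman-6-yl)ethanone | CC(=O)c1c(O)cc2OC(C)(C)CCc2c1O | intermediate
5 | 1-[5-hydroxy-7-(methoxymethoxy)-2,2-dimethylchroman-6-yl]ethanone | CC(=O)c1c(OCOC)cc2OC(C)(C)CCc2c1O | intermediate
6 | 4-hydroxy-5-(methoxymethoxy)-8,8-dimethyl-9,10-dihydro-2H,8H-pyrano[2,3-h]chromene-2-thione | S=c1cc(O)c2c(OCOC)cc3OC(C)(C)CCc3c2o1 | intermediate
7 | 5-(methoxymethoxy)-8,8-dimethyl-2-(methylsulfanyl)-9,10-dihydro-4H,8H-pyrano[2,3-h]chromen-4-one | CSc1cc(=O)c2c(OCOC)cc3OC(C)(C)CCc3c2o1 | intermediate
8 | 5-(methoxymethoxy)-8,8-dimethyl-2-(methylsulfonyl)-9,10-dihydro-4H,8H-pyrano[2,3-h]chromen-4-one | CS(=O)(=O)c1cc(=O)c2c(OCOC)cc3OC(C)(C)CCc3c2o1 | intermediate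
9 | 3,4-dihydroxybenzaldehyde | O=Cc1ccc(O)c(O)c1 | starting material
10 | 3-hydroxy-4-(methoxymethoxy)benzaldehyde | O=Cc1ccc(OCOC)c(O)c1 | intermediate
11 | 3-chloro-3-methylbut-1-yne | CC(C)(Cl)C#C | starting material
12 | 4-(methoxymethoxy)-3-[(2-methylbut-3-yn-2-yl)oxy]benzaldehyde | O=Cc1ccc(OCOC)c(OC(C)(C)C#C)c1 | intermediate
13 | 4-(methoxymethoxy)-3-[(2-methylbut-3-yn-2-yl)oxy]phenyl formate | O=COc1ccc(OCOC)c(OC(C)(C)C#C)c1 | intermediate
14 | 4-(methoxymethoxy)-3-[(2-methylbut-3-yn-2-yl)oxy]phenol | Oc1ccc(OCOC)c(OC(C)(C)C#C)c1 | intermediate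
15 | 5-(methoxymethoxy)-2-{4-(methoxymethoxy)-3-[(2-methylbut-3-yn-2-yl)oxy]phenoxy}-8,8-dimethyl-9,10-dihydro-4H,8H-pyrano[2,3-h]chromen-4-one | O=c1cc(Oc2ccc(OCOC)c(OC(C)(C)C#C)c2)oc2c3CCC(C)(C)Oc3cc(OCOC)c12 | intermediate
16 | 2-[3-hydroxy-4-(methoxymethoxy)-2-(3-methylbuta-1,2-dien-1-yl)phenoxy]-5-(methoxymethoxy)-8,8-dimethyl-9,10-dihydro-4H,8H-pyrano[2,3-h]chromen-4-one | O=c1cc(Oc2ccc(OCOC)c(O)c2C=C=C(C)C)oc2c3CCC(C)(C)Oc3cc(OCOC)c12 | intermediate
17 | 5-(methoxymethoxy)-2-{[8-(methoxymethoxy)-2,2-dimethyl-2H-chromen-5-yl]oxy}-8,8-dimethyl-9,10-dihydro-4H,8H-pyrano[2,3-h]chromen-4-one | O=c1cc(Oc2ccc(OCOC)c3OC(C)(C)C=Cc23)oc2c3CCC(C)(C)Oc3cc(OCOC)c12 | intermediate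
18 | formosanatin D bis(methoxymethyl) ether | O=c1c2c(OCOC)cc3OC(C)(C)CCc3c2oc2oc3c4C=CC(C)(C)Oc4c(OCOC)cc3c12 | intermediate
19 | formosanatin D | CC1(C)C=Cc2c(c(O)cc3c2oc2oc4c5c(cc(O)c4c(=O)c23)OC(C)(C)CC5)O1 | target

Total step count: 12
Longest linear sequence: 9 steps (steps 1–5, then 9–12). The ring B branch needs 3 steps (6–8) before the union in step 9.

Steps most likely to fail

**Step 11.**
- *What may go wrong:*
  - palladium may bind to the chromene double bond or acetoxypalladate it;
  - C3 may lose palladium by protonation before the second C–H bond is cleaved;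
  - silver may oxidise the electron-rich ring B;
  - the peri MOM group may be lost, after which the 5-OH/C4=O pair would chelate the catalyst.
- *Fallback:* it forms the same C3–C1' bond by a C–Br/C–H coupling under zerovalent palladium, which needs no oxidant. It sets out from 14 (with 8) and returns at 18. Phenol 14 is brominated with NBS (MeCN, −20 °C) at the carbon ortho to the hydroxyl and para to the propargyloxy group, giving 2-bromo-4-(methoxymethoxy)-5-[(2-methylbut-3-yn-2-yl)oxy]phenol F1. Displacement of sulfone 8 (K2CO3, DMF, rt) gives 2-{2-bromo-4-(methoxymethoxy)-5-[(2-methylbut-3-yn-2-yl)oxy]phenoxy}-5-(methoxymethoxy)-8,8-dimethyl-9,10-dihydro-4H,8H-pyrano[2,3-h]chromen-4-one F2. Heating as in step 10 consumes the alkyne and gives 2-{[6-bromo-8-(methoxymethoxy)-2,2-dimethyl-2H-chromen-5-yl]oxy}-5-(methoxymethoxy)-8,8-dimethyl-9,10-dihydro-4H,8H-pyrano[2,3-h]chromen-4-one F3. Intramolecular direct arylation of chromone C3–H then gives 18 (Pd(OAc)2, PCy3·HBF4, K2CO3, Me3CCO2H 30 mol %, DMA, 110 °C). This type of closure is known for 4-(2-bromoaryloxy)coumarins.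

**Step 1.**
- *What may go wrong:* the very electron-rich ring may be alkylated twice, the pyran may close through an ortho hydroxyl instead of the para hydroxyl, and the acid may interconvert the two chromans.
- *Fallback:* it replaces carbocation chemistry by a condensation–electrocyclisation followed by hydrogenation. It sets out from 1 and returns at 4. Compound 1 and 3-methylbut-2-enal are heated with ethylenediammonium diacetate (10 mol %) in toluene. Knoevenagel-type condensation and oxa-6π closure give 1-(5,7-dihydroxy-2,2-dimethyl-2H-chromen-6-yl)ethanone F4. Hydrogenation of its double bond (H2 1 atm, 10% Pd/C, EtOAc) gives 4.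

**Step 2.**
- *What may go wrong:* the two hydroxyls flanking the acetyl group may be poorly discriminated, which would carry the linear ring fusion forward unnoticed.
- *Fallback:* it inverts the logic, protecting both oxygens and then releasing one. It sets out from 4 and returns at 5. Exhaustive alkylation (NaH, MOMCl, DMF, 0 °C) gives 1-[5,7-bis(methoxymethoxy)-2,2-dimethylchroman-6-yl]ethanone F5. Mild methanolysis (I2 10 mol %, MeOH, rt) should first cleave the 5-OMOM group, which is flanked on both sides, twisted out of conjugation and strained. The phenol set free then chelates the ketone and slows the second cleavage, so the reaction should stop at 5.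

Further compounds
F1 | step 11 | 2-bromo-4-(methoxymethoxy)-5-[(2-methylbut-3-yn-2-yl)oxy]phenol | Oc1cc(OC(C)(C)C#C)c(OCOC)cc1Br
F2 | step 11 | 2-{2-bromo-4-(methoxymethoxy)-5-[(2-methylbut-3-yn-2-yl)oxy]phenoxy}-5-(methoxymethoxy)-8,8-dimethyl-9,10-dihydro-4H,8H-pyrano[2,3-h]chromen-4-one | O=c1cc(Oc2cc(OC(C)(C)C#C)c(OCOC)cc2Br)oc2c3CCC(C)(C)Oc3cc(OCOC)c12
F3 | step 11 | 2-{[6-bromo-8-(methoxymethoxy)-2,2-dimethyl-2H-chromen-5-yl]oxy}-5-(methoxymethoxy)-8,8-dimethyl-9,10-dihydro-4H,8H-pyrano[2,3-h]chromen-4-one | O=c1cc(Oc2c(Br)cc(OCOC)c3OC(C)(C)C=Cc23)oc2c3CCC(C)(C)Oc3cc(OCOC)c12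
F4 | step 1 | 1-(5,7-dihydroxy-2,2-dimethyl-2H-chromen-6-yl)ethanone | CC(=O)c1c(O)cc2OC(C)(C)C=Cc2c1O
F5 | step 2 | 1-[5,7-bis(methoxymethoxy)-2,2-dimethylchroman-6-yl]ethanone | CC(=O)c1c(OCOC)cc2OC(C)(C)CCc2c1OCOC
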